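The plan rests on cutting the aryl ether bond O1–C8a of the pyran ring (ring C). Because O1 sits on resorcinol ring A, ortho to the carbon that carries C4, the chroman can be closed by a palladium-catalysed intramolecular etherification of an open-chain secondary benzylic alcohol onto an ortho-bromoarene. This ring closure breaks no bond at C2 or C4, so both stereocentres are set in earlier steps by catalysts (C4 by an iminium-catalysed Friedel–Crafts alkylation, C2 by Noyori transfer hydrogenation) and the 2,4-trans relationship is programmed, not left to substrate bias. The precursor is a pentabenzylated (1R,3R)-1,3,3-triarylpropan-1-ol that carries bromine where O1 will bond.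

Key step: step 8

Assumption: 9-phenylnonanoic acid and [4-(benzyloxy)phenyl]magnesium bromide (THF solution) are taken as catalogue reagents, and lactol 10 is carried on as its mixture of anomers, which converge in step 5.

Step 1
Reactants: 1 2-bromo-4-hydroxybenzaldehyde
Product: 2 4-(benzyloxy)-2-bromobenzaldehyde
Conditions: BnBr, K2CO3, DMF, rt
Reagents that add atoms: benzyl bromide, BrCc1ccccc1
Why: Williamson etherification of the only phenol (SN2 of the phenoxide on benzyl bromide) should proceed cleanly, the aldehyde and the aryl bromide being inert to K2CO3.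

Step 2
Reactants: 2 4-(benzyloxy)-2-bromobenzaldehyde; 3 (triphenylphosphoranylidene)acetaldehyde
Product: 4 (2E)-3-[4-(benzyloxy)-2-bromophenyl]prop-2-enal
Conditions: 3 (1.1 equiv), toluene, 80 °C
Reagents that add atoms: none
Why: Wittig olefination with the stabilised formyl ylide should give the (E)-enal selectively, and a small excess of ylide limits a second homologation of the less electrophilic product.

Step 3
Reactants: 5 9-phenylnonanoic acid; 6 phloroglucinol
Product: 8 9-phenyl-1-(2,4,6-trihydroxyphenyl)nonan-1-one, via acid chloride 7 (not isolated)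
Conditions: (COCl)2, cat. DMF, CH2Cl2, 0 °C to rt; then 6, AlCl3, PhNO2/CH2Cl2, 0 to 40 °C; aq. HCl work-up
Reagents that add atoms: none
Why: Friedel–Crafts C-acylation of the threefold-symmetric phloroglucinol can give only one regioisomer, and the first acyl group deactivates the ring towards a second acylation.

Step 4
Reactants: 4 (2E)-3-[4-(benzyloxy)-2-bromophenyl]prop-2-enal; 8 9-phenyl-1-(2,4,6-trihydroxyphenyl)nonan-1-one (1.5 equiv)
Product: 10 1-[(4R)-4-[4-(benzyloxy)-2-bromophenyl]-2,5,7-trihydroxy-3,4-dihydro-2H-chromen-6-yl]-9-phenylnonan-1-one (lactol as both anomers), via open-chain aldehyde 9 (not isolated)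
Conditions: (S)-2-[diphenyl(trimethylsilyloxy)methyl]pyrrolidine (20 mol%), PhCO2H (20 mol%), CHCl3, 0 °C to rt
Reagents that add atoms: none
Why: In this iminium-catalysed Friedel–Crafts alkylation/hemiacetalisation of an electron-rich phenol with an enal, the CPh2OSiMe3 group of the (S)-catalyst shields the Re face of the β-carbon of the (E)-iminium ion, so the free nuclear carbon of 8 should add to the Si face and set the future C4 (R descriptor while bromine is present), after which the neighbouring non-chelated phenol traps the aldehyde as a temporary lactol.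

Step 5
Reactants: 10 lactol 1-[(4R)-4-[4-(benzyloxy)-2-bromophenyl]-2,5,7-trihydroxy-3,4-dihydro-2H-chromen-6-yl]-9-phenylnonan-1-one
Product: 11 (3R)-3-[4-(benzyloxy)-2-bromophenyl]-3-[2,4,6-tris(benzyloxy)-3-(9-phenylnonanoyl)phenyl]propanal
Conditions: BnBr (4 equiv), K2CO3, n-Bu4NI (cat.), DMF, rt to 45 °C
Reagents that add atoms: benzyl bromide, BrCc1ccccc1
Why: Under Williamson conditions K2CO3 opens the cyclic hemiacetal to its phenoxide-aldehyde form, and the three phenoxides should be O-benzylated in the polar aprotic solvent, which frees the aldehyde and leaves the carbinol of step 7 as the only future oxygen nucleophile.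

Step 6
Reactants: 11 (3R)-3-[4-(benzyloxy)-2-bromophenyl]-3-[2,4,6-tris(benzyloxy)-3-(9-phenylnonanoyl)phenyl]propanal; 12 [4-(benzyloxy)phenyl]magnesium bromide
Product: 14 (3R)-1-[4-(benzyloxy)phenyl]-3-[4-(benzyloxy)-2-bromophenyl]-3-[2,4,6-tris(benzyloxy)-3-(9-phenylnonanoyl)phenyl]propan-1-one, via bromomagnesium alkoxide 13 (not isolated)
Conditions: 12 (1.1 equiv), THF, −78 to 0 °C; then 1,1'-(azodicarbonyl)dipiperidine (1.5 equiv), THF, 0 °C to rt; aq. NH4Cl
Reagents that add atoms: none
Why: Grignard 1,2-addition to the unhindered aldehyde (the di-ortho-benzyloxy aryl ketone is shielded) gives the bromomagnesium alkoxide, which the azo compound should oxidise in the same flask by hydride transfer (Mukaiyama oxidation), so the C1 epimer mixture is never handled.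

Step 7
Reactants: 14 (3R)-1-[4-(benzyloxy)phenyl]-3-[4-(benzyloxy)-2-bromophenyl]-3-[2,4,6-tris(benzyloxy)-3-(9-phenylnonanoyl)phenyl]propan-1-one
Product: 15 (1R,3R)-1-[4-(benzyloxy)phenyl]-3-[4-(benzyloxy)-2-bromophenyl]-3-[2,4,6-tris(benzyloxy)-3-(9-phenylnonanoyl)phenyl]propan-1-ol
Conditions: RuCl[(R,R)-TsDPEN](p-cymene) (3 mol%), HCO2H/Et3N (5:2), CH2Cl2, 30 °C
Reagents that add atoms: none
Why: Noyori asymmetric transfer hydrogenation should deliver hydride to the aryl ketone under control of the (R,R)-ligand (CH/π contact of the 4-benzyloxyphenyl group with the cymene) to give the (1R)-carbinol, while the twisted di-ortho-substituted acyl ketone and the aryl bromide should not react.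

Step 8
Reactants: 15 (1R,3R)-1-[4-(benzyloxy)phenyl]-3-[4-(benzyloxy)-2-bromophenyl]-3-[2,4,6-tris(benzyloxy)-3-(9-phenylnonanoyl)phenyl]propan-1-ol
Product: 16 1-[2,4,6-tris(benzyloxy)-3-[(2R,4S)-7-(benzyloxy)-2-[4-(benzyloxy)phenyl]-3,4-dihydro-2H-chromen-4-yl]phenyl]-9-phenylnonan-1-one
Conditions: Pd(OAc)2 (5 mol%), rac-2-(di-tert-butylphosphino)-1,1'-binaphthyl (6 mol%), Cs2CO3 (1.5 equiv), toluene, 80 °C
Reagents that add atoms: none
Why: Pd(OAc)2 and the bulky biaryl phosphine give a monoligated zerovalent palladium species that inserts into the C8a–Br bond, the carbinol is deprotonated by Cs2CO3 and displaces bromide on the divalent palladium centre, and C–O reductive elimination from the resulting seven-membered aryl(alkoxo)palladium chelate forms O1–C8a. The closest known reaction type is the Buchwald–Hartwig intramolecular etherification of secondary alcohols with ortho-haloarenes to 2-substituted chromans. Ring C is the only ring closed, as a six-membered ring by reductive elimination that contracts the seven-membered palladacycle (exo attack of the tethered alkoxide on the aryl carbon). No stereocentre is created: C2 and C4 were set in steps 7 and 4 and no bond to either carbon is broken, so the (1R,3R) alcohol maps with retention onto the (2R,4S) trans flavan. The step needs C–O reductive elimination to outrun β-hydride elimination of the benzylic alkoxide, which the hindered electron-rich phosphine and the favourable six-membered closure should secure, and it needs a single oxygen nucleophile, which is secured because every phenol is benzylated and the weak base leaves the twisted di-ortho-substituted ketone unenolised.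

Step 9
Reactants: 16 1-[2,4,6-tris(benzyloxy)-3-[(2R,4S)-7-(benzyloxy)-2-[4-(benzyloxy)phenyl]-3,4-dihydro-2H-chromen-4-yl]phenyl]-9-phenylnonan-1-one
Product: 17 1-[2,4,6-trihydroxy-3-[(2R,4S)-7-hydroxy-2-(4-hydroxyphenyl)-3,4-dihydro-2H-chromen-4-yl]phenyl]-9-phenylnonan-1-one (CNP0175574.3)
Conditions: H2 (1 atm), Pd/C (10 wt% palladium on carbon), EtOAc/MeOH, rt
Reagents that add atoms: none
Why: Hydrogenolysis of the five aryl benzyl ethers should be faster than opening of the cyclic benzylic ether at C2 or reduction of the hydrogen-bonded aryl ketone in neutral medium at room temperature, and it touches neither stereocentre.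

Compound list
1 | 2-bromo-4-hydroxybenzaldehyde | O=Cc1ccc(O)cc1Br | starting material
2 | 4-(benzyloxy)-2-bromobenzaldehyde | O=Cc1ccc(OCc2ccccc2)cc1Br | intermediate
3 | (triphenylphosphoranylidene)acetaldehyde | O=CC=P(c1ccccc1)(c1ccccc1)c1ccccc1 | starting material
4 | (2E)-3-[4-(benzyloxy)-2-bromophenyl]prop-2-enal | O=C/C=C/c1ccc(OCc2ccccc2)cc1Br | intermediate
5 | 9-phenylnonanoic acid | OC(=O)CCCCCCCCc1ccccc1 | starting material
6 | phloroglucinol (benzene-1,3,5-triol) | Oc1cc(O)cc(O)c1 | starting material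
7 | 9-phenylnonanoyl chloride | ClC(=O)CCCCCCCCc1ccccc1 | intermediate
8 | 9-phenyl-1-(2,4,6-trihydroxyphenyl)nonan-1-one | O=C(CCCCCCCCc1ccccc1)c1c(O)cc(O)cc1O | intermediate
9 | (3R)-3-[4-(benzyloxy)-2-bromophenyl]-3-[2,4,6-trihydroxy-3-(9-phenylnonanoyl)phenyl]propanal | O=C(CCCCCCCCc1ccccc1)c1c(O)cc(O)c([C@@H](CC=O)c2ccc(OCc3ccccc3)cc2Br)c1O | intermediate
10 | 1-[(4R)-4-[4-(benzyloxy)-2-bromophenyl]-2,5,7-trihydroxy-3,4-dihydro-2H-chromen-6-yl]-9-phenylnonan-1-one (lactol as both anomers) | O=C(CCCCCCCCc1ccccc1)c1c(O)cc2OC(O)C[C@@H](c3ccc(OCc4ccccc4)cc3Br)c2c1O | intermediate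
11 | (3R)-3-[4-(benzyloxy)-2-bromophenyl]-3-[2,4,6-tris(benzyloxy)-3-(9-phenylnonanoyl)phenyl]propanal | O=C(CCCCCCCCc1ccccc1)c1c(OCc2ccccc2)cc(OCc2ccccc2)c([C@@H](CC=O)c2ccc(OCc3ccccc3)cc2Br)c1OCc1ccccc1 | intermediate
12 | [4-(benzyloxy)phenyl]magnesium bromide | Br[Mg]c1ccc(OCc2ccccc2)cc1 | starting material
13 | bromomagnesium alkoxide of (3R)-1-[4-(benzyloxy)phenyl]-3-[4-(benzyloxy)-2-bromophenyl]-3-[2,4,6-tris(benzyloxy)-3-(9-phenylnonanoyl)phenyl]propan-1-ol (both C1 epimers) | O=C(CCCCCCCCc1ccccc1)c1c(OCc2ccccc2)cc(OCc2ccccc2)c([C@@H](CC(O[Mg]Br)c2ccc(OCc3ccccc3)cc2)c2ccc(OCc3ccccc3)cc2Br)c1OCc1ccccc1 | intermediate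
14 | (3R)-1-[4-(benzyloxy)phenyl]-3-[4-(benzyloxy)-2-bromophenyl]-3-[2,4,6-tris(benzyloxy)-3-(9-phenylnonanoyl)phenyl]propan-1-one | O=C(CCCCCCCCc1ccccc1)c1c(OCc2ccccc2)cc(OCc2ccccc2)c([C@@H](CC(=O)c2ccc(OCc3ccccc3)cc2)c2ccc(OCc3ccccc3)cc2Br)c1OCc1ccccc1 | intermediate
15 | (1R,3R)-1-[4-(benzyloxy)phenyl]-3-[4-(benzyloxy)-2-bromophenyl]-3-[2,4,6-tris(benzyloxy)-3-(9-phenylnonanoyl)phenyl]propan-1-ol | O=C(CCCCCCCCc1ccccc1)c1c(OCc2ccccc2)cc(OCc2ccccc2)c([C@@H](C[C@H](c2ccc(OCc3ccccc3)cc2)O)c2ccc(OCc3ccccc3)cc2Br)c1OCc1ccccc1 | intermediate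
16 | 1-[2,4,6-tris(benzyloxy)-3-[(2R,4S)-7-(benzyloxy)-2-[4-(benzyloxy)phenyl]-3,4-dihydro-2H-chromen-4-yl]phenyl]-9-phenylnonan-1-one | O=C(CCCCCCCCc1ccccc1)c1c(OCc2ccccc2)cc(OCc2ccccc2)c([C@H]2C[C@H](c3ccc(OCc4ccccc4)cc3)Oc3cc(OCc4ccccc4)ccc32)c1OCc1ccccc1 | intermediate
17 | 1-[2,4,6-trihydroxy-3-[(2R,4S)-7-hydroxy-2-(4-hydroxyphenyl)-3,4-dihydro-2H-chromen-4-yl]phenyl]-9-phenylnonan-1-one | O=C(CCCCCCCCc1ccccc1)c1c(O)cc(O)c([C@H]2C[C@H](c3ccc(O)cc3)Oc3cc(O)ccc32)c1O | target

Total step count: 9. Longest linear sequence: 8 steps (steps 1, 2, 4, 5, 6, 7, 8, 9 from compound 1); step 3 is a one-step side branch.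

Steps most likely to fail

Step 8. β-Hydride elimination from the aryl(alkoxo)palladium intermediate could outrun C–O reductive elimination, giving net oxidation of the carbinol with hydrodebromination, and oxidative addition at the crowded ortho-substituted bromide could be slow. The fallback closes the other ether bond, O1–C2, by SN2 with inversion. It sets out from ketone 14 and returns at 16. Palladium-catalysed hydroxylation of the aryl bromide (Pd2(dba)3, 2-di-tert-butylphosphino-2',4',6'-triisopropylbiphenyl, KOH, 1,4-dioxane/H2O, 100 °C) should give (3S)-1-[4-(benzyloxy)phenyl]-3-[4-(benzyloxy)-2-hydroxyphenyl]-3-[2,4,6-tris(benzyloxy)-3-(9-phenylnonanoyl)phenyl]propan-1-one F1. Transfer hydrogenation with the enantiomeric catalyst RuCl[(S,S)-TsDPEN](p-cymene) should then give (1S,3S)-1-[4-(benzyloxy)phenyl]-3-[4-(benzyloxy)-2-hydroxyphenyl]-3-[2,4,6-tris(benzyloxy)-3-(9-phenylnonanoyl)phenyl]propan-1-ol F2. Mitsunobu cyclisation of the single free phenol onto the carbinol (PPh3, diisopropyl azodicarboxylate, THF, 0 °C) should invert C1 and give 16; partial ionisation of the electron-rich benzylic carbinol is the risk of this variant, which is why it is not the main line.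

Step 4. The acyl group lowers the nucleophilicity of the phloroglucinol, so conjugate addition to the iminium ion could be slow and give way to 1,2-addition/condensation or to double alkylation. The fallback uses the more nucleophilic parent phenol and installs the acyl chain later. It sets out from enal 4 and phloroglucinol 6 and returns at 14. The same catalyst should give (4R)-4-[4-(benzyloxy)-2-bromophenyl]-3,4-dihydro-2H-chromene-2,5,7-triol F3. Benzylation (BnBr, K2CO3, DMF) should open it to (3R)-3-[4-(benzyloxy)-2-bromophenyl]-3-[2,4,6-tris(benzyloxy)phenyl]propanal F4. Addition of 12 followed by oxidation with 1,1'-(azodicarbonyl)dipiperidine should give (3R)-1-[4-(benzyloxy)phenyl]-3-[4-(benzyloxy)-2-bromophenyl]-3-[2,4,6-tris(benzyloxy)phenyl]propan-1-one F5. Mixed-anhydride Friedel–Crafts acylation with acid 5 and (CF3CO)2O (CH2Cl2, 0 °C) at one of the two equivalent free positions of the tribenzyloxy ring, by far the most electron-rich arene, should give 14.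

Step 5. Benzylation of the hydrogen-bonded, doubly flanked hydroxyl is slow, and during that time the free aldehyde could undergo aldol self-condensation or base-mediated retro-Michael cleavage at the future C4; C-benzylation at the remaining nuclear position is a further side reaction. The fallback removes the aldehyde before the base treatment. It sets out from lactol 10 and returns at 14. Excess 12 (6 equiv, THF, 0 °C to rt) should open the lactol to 1-[3-[(1R)-1-[4-(benzyloxy)-2-bromophenyl]-3-[4-(benzyloxy)phenyl]-3-hydroxypropyl]-2,4,6-trihydroxyphenyl]-9-phenylnonan-1-one F6 (both carbinol epimers). Benzylation of its three phenols (BnBr, K2CO3, DMF, 60 °C) should give (3R)-1-[4-(benzyloxy)phenyl]-3-[4-(benzyloxy)-2-bromophenyl]-3-[2,4,6-tris(benzyloxy)-3-(9-phenylnonanoyl)phenyl]propan-1-ol F7 (both carbinol epimers). Dess–Martin periodinane (CH2Cl2, rt) should then give 14.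

Further compounds
F1 | step 8 | (3S)-1-[4-(benzyloxy)phenyl]-3-[4-(benzyloxy)-2-hydroxyphenyl]-3-[2,4,6-tris(benzyloxy)-3-(9-phenylnonanoyl)phenyl]propan-1-one | O=C(CCCCCCCCc1ccccc1)c1c(OCc2ccccc2)cc(OCc2ccccc2)c([C@@H](CC(=O)c2ccc(OCc3ccccc3)cc2)c2ccc(OCc3ccccc3)cc2O)c1OCc1ccccc1
F2 | step 8 | (1S,3S)-1-[4-(benzyloxy)phenyl]-3-[4-(benzyloxy)-2-hydroxyphenyl]-3-[2,4,6-tris(benzyloxy)-3-(9-phenylnonanoyl)phenyl]propan-1-ol | O=C(CCCCCCCCc1ccccc1)c1c(OCc2ccccc2)cc(OCc2ccccc2)c([C@@H](C[C@@H](c2ccc(OCc3ccccc3)cc2)O)c2ccc(OCc3ccccc3)cc2O)c1OCc1ccccc1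
F3 | step 4 | (4R)-4-[4-(benzyloxy)-2-bromophenyl]-3,4-dihydro-2H-chromene-2,5,7-triol (both anomers) | Oc1cc2OC(O)C[C@@H](c3ccc(OCc4ccccc4)cc3Br)c2c(O)c1
F4 | step 4 | (3R)-3-[4-(benzyloxy)-2-bromophenyl]-3-[2,4,6-tris(benzyloxy)phenyl]propanal | O=CC[C@@H](c1ccc(OCc2ccccc2)cc1Br)c1c(OCc2ccccc2)cc(OCc2ccccc2)cc1OCc1ccccc1
F5 | step 4 | (3R)-1-[4-(benzyloxy)phenyl]-3-[4-(benzyloxy)-2-bromophenyl]-3-[2,4,6-tris(benzyloxy)phenyl]propan-1-one | O=C(C[C@@H](c1ccc(OCc2ccccc2)cc1Br)c1c(OCc2ccccc2)cc(OCc2ccccc2)cc1OCc1ccccc1)c1ccc(OCc2ccccc2)cc1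
F6 | step 5 | 1-[3-[(1R)-1-[4-(benzyloxy)-2-bromophenyl]-3-[4-(benzyloxy)phenyl]-3-hydroxypropyl]-2,4,6-trihydroxyphenyl]-9-phenylnonan-1-one (both carbinol epimers) | O=C(CCCCCCCCc1ccccc1)c1c(O)cc(O)c([C@@H](CC(O)c2ccc(OCc3ccccc3)cc2)c2ccc(OCc3ccccc3)cc2Br)c1O
F7 | step 5 | (3R)-1-[4-(benzyloxy)phenyl]-3-[4-(benzyloxy)-2-bromophenyl]-3-[2,4,6-tris(benzyloxy)-3-(9-phenylnonanoyl)phenyl]propan-1-ol (both carbinol epimers) | O=C(CCCCCCCCc1ccccc1)c1c(OCc2ccccc2)cc(OCc2ccccc2)c([C@@H](CC(O)c2ccc(OCc3ccccc3)cc2)c2ccc(OCc3ccccc3)cc2Br)c1OCc1ccccc1
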